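**Retrosynthetic overview**
- The aryl ether C11–O bond is made last, by Mitsunobu coupling of a bicyclic keto alcohol with umbelliferone.
- The C9–C11 bond and the C9 stereocentre come from a [2,3]-Wittig–Still rearrangement of a C7 O-stannylmethyl ether (1,3-chirality transfer from C7); the allylic alcohol comes from Wharton transposition of an α,β-epoxy ketone.
- Ring A (the only ring that is built) closes at C3–C4 by hydrogen-atom-transfer radical cyclisation of the isopropenyl group onto a pendant nitrile, which also creates the gem-dimethyl group and the C3 ketone.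
- Quaternary C10 is set by methylation, then cyanoethylation anti to the C5 isopropenyl group; the enone is masked as the epoxide that is needed later anyway.
- Ring B is bought as (S)-(+)-carvone (its stereocentre becomes C5); order: ring B (bought), then ring A, then the coumarin ether.

Assumption: decalin atoms are called by drimane locants (C3 ketone carbon, C4 gem-dimethyl carbon, C5 ring-fusion CH, C7=C8 alkene, C9 the CH bearing C11H2–O, C10 angular-methyl carbon), and Bu3SnCH2I is a bought reagent.

**Step 1**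
Reactants: 1 (S)-(+)-carvone
Product: 3 (5S,6R)-2,6-dimethyl-5-(prop-1-en-2-yl)cyclohex-2-en-1-one (6-methylcarvone; trans epimer shown), via lithium dienolate 2 (not isolated)
Conditions: LiN(i-Pr)2, THF, −78 °C; MeI, −78 to 0 °C
Reagents that add atoms: iodomethane, CI
Why: Kinetic deprotonation gives the cross-conjugated lithium dienolate, which is methylated at C10 (enolate alkylation); the new centre forms as an epimer mixture that does not matter because C10 is enolised again in step 3.

**Step 2**
Reactants: 3 6-methylcarvone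
Product: 4 (1S,3R,4S,6S)-1,3-dimethyl-4-(prop-1-en-2-yl)-7-oxabicyclo[4.1.0]heptan-2-one
Conditions: 35% H2O2, NaOH (cat.), MeOH, 0 °C
Reagents that add atoms: hydrogen peroxide, OO
Why: Weitz–Scheffer nucleophilic epoxidation touches only the enone, and hydroperoxide adds axially to C7 on the face opposite the C5 isopropenyl group, which sets C7 and C8 (epoxide trans to isopropenyl).

**Step 3**
Reactants: 4 epoxy ketone; 5 acrylonitrile
Product: 7 3-[(1S,3R,4R,6S)-1,3-dimethyl-2-oxo-4-(prop-1-en-2-yl)-7-oxabicyclo[4.1.0]heptan-3-yl]propanenitrile, via potassium enolate 6 (not isolated)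
Conditions: KOt-Bu (15 mol %), t-BuOH/THF, 0 °C to rt
Reagents that add atoms: none
Why: Base-catalysed Michael addition (cyanoethylation) at the only enolisable carbon; the neighbouring isopropenyl group sits pseudoaxial to avoid allylic 1,2-strain with the C10 methyl, so acrylonitrile enters trans to it and sets quaternary C10, while the epoxide prevents a second Michael addition into the former enone.

**Step 4**
Reactants: 7 cyanoethyl epoxy ketone
Product: 9 (2S,3S,4aR,8aR)-2,3-epoxy-2,5,5,8a-tetramethyloctahydronaphthalene-1,6(2H,5H)-dione, via ketimine 8 (not isolated)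
Conditions: Fe(acac)3 (30 mol %), PhSiH3, EtOH, 60 °C; then aq. AcOH, THF, 40 °C
Reagents that add atoms: water, O
Why: Metal-hydride hydrogen atom transfer to the isopropenyl group gives the tertiary C4 radical, which closes ring A by 6-exo addition to the nitrile carbon (radical cyclisation onto a nitrile), and the imine is hydrolysed to the C3 ketone; no new stereocentre forms and the trans ring fusion follows from the trans relation of the two tethered groups.

**Step 5**
Reactants: 9 epoxy dione
Product: 10 (2S,3S,4aR,8aR)-2,3-epoxy-6,6-(ethylenedioxy)-2,5,5,8a-tetramethyloctahydronaphthalen-1(2H)-one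
Conditions: HOCH2CH2OH, PPTS (cat.), benzene, reflux (Dean–Stark)
Reagents that add atoms: ethylene glycol, OCCO
Why: Acid-catalysed ketalisation goes only at the ring A ketone, because the ring B carbonyl is flanked by two fully substituted carbons and deactivated by the α-epoxide, which survives the weak acid.

**Step 6**
Reactants: 10 epoxy ketone ketal
Product: 12 (2S,4aS,8aS)-7,7-(ethylenedioxy)-3,4a,8,8-tetramethyl-1,2,4a,5,6,7,8,8a-octahydronaphthalen-2-ol, via epoxy hydrazone 11 (not isolated)
Conditions: N2H4·H2O, AcOH (cat.), MeOH, 0 to 40 °C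
Reagents that add atoms: none
Why: Wharton transposition: the epoxy hydrazone opens to a vinyl diazene that loses N2, giving the C8=C9 alkene and the C7 alcohol; the C7–O bond is not broken, so C7 keeps the configuration set in step 2.

**Step 7**
Reactants: 12 allylic alcohol
Product: 14 tributyl({[(2S,4aS,8aS)-7,7-(ethylenedioxy)-3,4a,8,8-tetramethyl-1,2,4a,5,6,7,8,8a-octahydronaphthalen-2-yl]oxy}methyl)stannane, via potassium alkoxide 13 (not isolated)
Conditions: KH, THF, 0 °C; Bu3SnCH2I, 18-crown-6 (cat.), rt
Reagents that add atoms: (iodomethyl)tributylstannane, CCCC[Sn](CCCC)(CCCC)CI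
Why: Williamson etherification of the alkoxide with the reactive primary iodide; no stereocentre is touched.

**Step 8**
Reactants: 14 stannylmethyl ether
Product: 17 (4aR,5S,8aS)-5-(hydroxymethyl)-1,1,4a,6-tetramethyl-3,4,4a,5,8,8a-hexahydronaphthalen-2(1H)-one, via lithiomethyl ether 15 (not isolated), via ketal alcohol 16 (not isolated)
Conditions: n-BuLi, THF, −78 to −40 °C; then 1 M HCl, THF, rt
Reagents that add atoms: water, O
Why: Tin–lithium exchange gives the α-alkoxy organolithium, which undergoes the suprafacial [2,3]-Wittig–Still sigmatropic rearrangement through a five-membered envelope transition state; the C9–C11 bond forms on the face that carried the pseudoaxial C7–O bond (trans to the angular methyl), the alkene moves to C7=C8, and the acid then hydrolyses the dioxolane.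

**Step 9**
Reactants: 17 keto alcohol; 18 umbelliferone (7-hydroxy-2H-chromen-2-one)
Product: 19 7-{[(1S,4aS,8aR)-2,5,5,8a-tetramethyl-6-oxo-1,4,4a,5,6,7,8,8a-octahydronaphthalen-1-yl]methoxy}-2H-chromen-2-one
Conditions: PPh3, DIAD, THF, 0 °C to rt
Reagents that add atoms: none
Why: Mitsunobu etherification of the primary alcohol by the acidic phenol forms the aryl ether at the CH2 carbon, so no stereocentre is involved.

**Compound list**
1 | (S)-(+)-carvone, (5S)-2-methyl-5-(prop-1-en-2-yl)cyclohex-2-en-1-one | CC1=CC[C@@H](CC1=O)C(C)=C | starting material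
2 | lithium cross-conjugated dienolate of 1 (O–Li on the former carbonyl carbon, C5 unchanged) | CC1=CC[C@@H](C=C1O[Li])C(C)=C | intermediate
3 | (5S,6R)-2,6-dimethyl-5-(prop-1-en-2-yl)cyclohex-2-en-1-one (6-methylcarvone, trans epimer; C6 epimers both usable) | CC1=CC[C@@H]([C@@H](C)C1=O)C(C)=C | intermediate
4 | (1S,3R,4S,6S)-1,3-dimethyl-4-(prop-1-en-2-yl)-7-oxabicyclo[4.1.0]heptan-2-one (epoxide trans to isopropenyl) | C[C@]12O[C@H]1C[C@H](C(C)=C)[C@@H](C)C2=O | intermediate
5 | acrylonitrile | C=CC#N | starting material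
6 | potassium enolate of 4 (enolate between the carbonyl carbon and the methyl-bearing α-carbon; other centres as in 4) | C[C@]12O[C@H]1C[C@H](C(C)=C)C(C)=C2[O-].[K+] | intermediate
7 | 3-[(1S,3R,4R,6S)-1,3-dimethyl-2-oxo-4-(prop-1-en-2-yl)-7-oxabicyclo[4.1.0]heptan-3-yl]propanenitrile | C[C@]12O[C@H]1C[C@H](C(C)=C)[C@@](C)(CCC#N)C2=O | intermediate
8 | C3 N–H ketimine of 9 (6-imino analogue, same stereocentres) | C[C@]12O[C@H]1C[C@@H]3C(C)(C)C(=N)CC[C@@]3(C)C2=O | intermediate
9 | (2S,3S,4aR,8aR)-2,3-epoxy-2,5,5,8a-tetramethyloctahydronaphthalene-1,6(2H,5H)-dione (trans-fused) | C[C@]12O[C@H]1C[C@@H]3C(C)(C)C(=O)CC[C@@]3(C)C2=O | intermediate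
10 | (2S,3S,4aR,8aR)-2,3-epoxy-6,6-(ethylenedioxy)-2,5,5,8a-tetramethyloctahydronaphthalen-1(2H)-one | C[C@]12O[C@H]1C[C@@H]3C(C)(C)C4(OCCO4)CC[C@@]3(C)C2=O | intermediate
11 | hydrazone of 10 at the ring B carbonyl (C=N geometry not defined) | C[C@]12O[C@H]1C[C@@H]3C(C)(C)C4(OCCO4)CC[C@@]3(C)C2=NN | intermediate
12 | (2S,4aS,8aS)-7,7-(ethylenedioxy)-3,4a,8,8-tetramethyl-1,2,4a,5,6,7,8,8a-octahydronaphthalen-2-ol | CC1=C[C@]2(C)CCC3(OCCO3)C(C)(C)[C@H]2C[C@@H]1O | intermediate
13 | potassium alkoxide of 12 | CC1=C[C@]2(C)CCC3(OCCO3)C(C)(C)[C@H]2C[C@@H]1[O-].[K+] | intermediate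
14 | tributyl({[(2S,4aS,8aS)-7,7-(ethylenedioxy)-3,4a,8,8-tetramethyl-1,2,4a,5,6,7,8,8a-octahydronaphthalen-2-yl]oxy}methyl)stannane | CC1=C[C@]2(C)CCC3(OCCO3)C(C)(C)[C@H]2C[C@@H]1OC[Sn](CCCC)(CCCC)CCCC | intermediate
15 | lithiomethyl ether of 12 (Li in place of SnBu3 in 14) | CC1=C[C@]2(C)CCC3(OCCO3)C(C)(C)[C@H]2C[C@@H]1OC[Li] | intermediate
16 | [(1S,4aS,8aR)-6,6-(ethylenedioxy)-2,5,5,8a-tetramethyl-1,4,4a,5,6,7,8,8a-octahydronaphthalen-1-yl]methanol | CC1=CC[C@@H]2C(C)(C)C3(OCCO3)CC[C@@]2(C)[C@H]1CO | intermediate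
17 | (4aR,5S,8aS)-5-(hydroxymethyl)-1,1,4a,6-tetramethyl-3,4,4a,5,8,8a-hexahydronaphthalen-2(1H)-one | CC1=CC[C@@H]2C(C)(C)C(=O)CC[C@@]2(C)[C@H]1CO | intermediate
18 | umbelliferone, 7-hydroxy-2H-chromen-2-one | O=c1ccc2ccc(O)cc2o1 | starting material
19 | 7-{[(1S,4aS,8aR)-2,5,5,8a-tetramethyl-6-oxo-1,4,4a,5,6,7,8,8a-octahydronaphthalen-1-yl]methoxy}-2H-chromen-2-one | CC1=CC[C@@H]2C(C)(C)C(=O)CC[C@@]2(C)[C@H]1COc1ccc2ccc(=O)oc2c1 | target

**Totals**
Total step count: 9. Longest linear sequence: 9 steps (1 to 19).

**Steps most likely to fail**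

Step 4 (radical closure onto the nitrile). Addition of the tertiary radical to an unactivated nitrile is slow, so simple reduction of the isopropenyl group may win. The fallback sets out from 4 and comes back at 9. The kinetic lithium enolate of 4 (LiN(i-Pr)2, THF, −78 °C) is alkylated with allyl bromide, again trans to isopropenyl, to give the allyl epoxy ketone F1. Aldehyde-selective Wacker oxidation of the monosubstituted alkene (PdCl2(PhCN)2, CuCl2, AgNO2, O2, t-BuOH/MeNO2) gives the aldehyde F2. The same Fe(acac)3/PhSiH3 hydrogen atom transfer then closes ring A onto the much more reactive aldehyde carbonyl to give the hydroxy epoxy ketone F3 as C3 epimers. Dess–Martin oxidation of F3 gives 9.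

Step 6 (Wharton transposition). The ring B carbonyl is flanked by two fully substituted carbons, so hydrazone formation may be too slow. The fallback sets out from 10 and comes back at 12, and it needs no condensation at that carbonyl. NaBH4 (MeOH, 0 °C) reduces the ketone to the epoxy alcohol F4 (carbinol epimers). NaH, CS2 and MeI convert F4 into the xanthate F5. Bu3SnH/AIBN in refluxing benzene generates the C9 radical, which opens the adjacent epoxide to the C7 alkoxy radical and, after hydrogen transfer, gives 12 with C7 unchanged.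

Step 9 (Mitsunobu etherification). The primary alcohol is axial and sits next to a quaternary carbon, so displacement at C11 may be slow or give elimination. The fallback sets out from 14 and comes back at 19. The rearrangement of 14 is quenched with aqueous NH4Cl instead of acid, so that the ketal alcohol 16 is isolated. Compound 16 is coupled with bought 7-bromocoumarin by palladium-catalysed C–O cross-coupling ([Pd(allyl)Cl]2, RockPhos, Cs2CO3, toluene, 90 °C), which forms the aryl–oxygen bond instead of the alkyl–oxygen bond and gives the ketal aryl ether F6. PPTS in aqueous acetone then removes the dioxolane to give 19.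

**Further compounds**
F1 | step 4 | (1S,3R,4R,6S)-1,3-dimethyl-3-(prop-2-en-1-yl)-4-(prop-1-en-2-yl)-7-oxabicyclo[4.1.0]heptan-2-one | C[C@]12O[C@H]1C[C@H](C(C)=C)[C@@](C)(CC=C)C2=O
F2 | step 4 | 3-[(1S,3R,4R,6S)-1,3-dimethyl-2-oxo-4-(prop-1-en-2-yl)-7-oxabicyclo[4.1.0]heptan-3-yl]propanal | C[C@]12O[C@H]1C[C@H](C(C)=C)[C@@](C)(CCC=O)C2=O
F3 | step 4 | (2S,3S,4aR,8aR)-2,3-epoxy-6-hydroxy-2,5,5,8a-tetramethyloctahydronaphthalen-1(2H)-one (C6 carbinol epimers) | C[C@]12O[C@H]1C[C@@H]3C(C)(C)C(O)CC[C@@]3(C)C2=O
F4 | step 6 | ring B carbinol from reduction of 10 (C1–OH in place of C1=O, carbinol epimers, other centres as in 10) | C[C@]12O[C@H]1C[C@@H]3C(C)(C)C4(OCCO4)CC[C@@]3(C)C2O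
F5 | step 6 | O-alkyl S-methyl xanthate of F4 | C[C@]12O[C@H]1C[C@@H]3C(C)(C)C4(OCCO4)CC[C@@]3(C)C2OC(=S)SC
F6 | step 9 | ethylene ketal of 19 at the ring A ketone | CC1=CC[C@@H]2C(C)(C)C3(OCCO3)CC[C@@]2(C)[C@H]1COc1ccc2ccc(=O)oc2c1
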